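The cyclohexene ring fused to pyrrole C1=C9a (tuberostemonine numbering, see remarks) is read as a Diels–Alder adduct: the pyrrole double bond sits where the cycloadduct alkene belongs, and the lactone ester O–C14(=O)–C13 already ties C11 to C12. A pyrrole-2,3-quinodimethane (exocyclic C9=C9a and C1=C12), released by fluoride from a C9-silyl, C12-acetoxy aldol ester, cyclises onto its own (E)-but-1-enyl ester. One operation makes C9–C10 and C11–C12, closes the carbocycle and the lactone, and sets C9–C12 under control of C13, which an Evans aldol installs. C13 is then inverted by kinetic protonation and the second lactone is built on C3.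

Key step: step 8

Remarks
- Numbering used for all compounds: pyrrole C1, C2, C3, N4, C9a; azepine N4–C5–C6–C7–C8–C9–C9a; cyclohexene C1–C9a–C9–C10(Et)–C11(O)–C12; lactone C11–O–C14(=O)–C13(Me)–C12; second lactone on C3: C18(O)–C19–C20(Me)–C21(=O). Target: 9R,10R,11S,12R,13R,18R,20S.
- Assumption: the silicon-bearing C9 of 5, 6, 8, 9, 13 and 14 is racemic and drawn without configuration; both epimers converge at the trigonal C9 of 15.
- Assumption: 2-methyl-1H-pyrrole-3-carbonitrile (1) is taken as a purchasable building block (otherwise one Hantzsch step from 3-aminocrotononitrile and chloroacetaldehyde).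

Step 1
Reactants: 1 2-methyl-1H-pyrrole-3-carbonitrile; 2 1,4-dibromobutane
Product: 3 1-(4-bromobutyl)-2-methyl-1H-pyrrole-3-carbonitrile
Conditions: NaH, DMF, 0 °C; then 2 (5 equiv), 0 °C → rt
Reagents that add atoms: none
Why: SN2 N-alkylation of the sodium pyrrolide; the excess of 2 suppresses double substitution.

Step 2
Reactants: 3 1-(4-bromobutyl)-2-methyl-1H-pyrrole-3-carbonitrile
Product: 5 9-(trimethylsilyl)-6,7,8,9-tetrahydro-5H-pyrrolo[1,2-a]azepine-1-carbonitrile (racemic), via bicyclic nitrile 4 (not isolated)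
Conditions: LiN(i-Pr)2 (1.05 equiv), THF (0.02 M), −78 → 0 °C; recool to −78 °C, LiN(i-Pr)2 (1.2 equiv); Me3SiCl, −78 → 0 °C
Reagents that add atoms: chlorotrimethylsilane, C[Si](C)(C)Cl
Why: Lateral lithiation of the 2-methyl group (vinylogous to the nitrile) and 7-exo-tet intramolecular alkylation close the azepine ring, and a second lateral lithiation at ring carbon C9 with C-silylation installs the trigger for step 8; C9 needs no control because it becomes trigonal.

Step 3
Reactants: 5 9-(trimethylsilyl)-6,7,8,9-tetrahydro-5H-pyrrolo[1,2-a]azepine-1-carbonitrile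
Product: 6 9-(trimethylsilyl)-6,7,8,9-tetrahydro-5H-pyrrolo[1,2-a]azepine-1-carbaldehyde (racemic)
Conditions: i-Bu2AlH, CH2Cl2, −78 → 0 °C; aq. KNaC4H4O6 (pH 7), rt
Reagents that add atoms: water, O
Why: Partial nitrile reduction: hydride addition stops at the N-aluminio imine, which neutral aqueous work-up hydrolyses to the aldehyde without acid that could protodesilylate C9.

Step 4
Reactants: 6 9-(trimethylsilyl)-6,7,8,9-tetrahydro-5H-pyrrolo[1,2-a]azepine-1-carbaldehyde; 7 (S)-4-benzyl-3-propanoyl-1,3-oxazolidin-2-one
Product: 8 (S)-4-benzyl-3-{(2S,3S)-3-hydroxy-2-methyl-3-[9-(trimethylsilyl)-6,7,8,9-tetrahydro-5H-pyrrolo[1,2-a]azepin-1-yl]propanoyl}-1,3-oxazolidin-2-one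
Conditions: 7, n-Bu2BOTf, i-Pr2NEt, CH2Cl2, −78 → 0 °C; then 6, −78 → 0 °C; pH 7 buffer, MeOH, H2O2, 0 °C
Reagents that add atoms: none
Why: Evans syn-aldol: the Z-boron enolate of 7 adds through a Zimmerman–Traxler chair on the face away from the benzyl group, which sets C13 as S (and C12 as S); C13 is the control element of the key step, whereas the C12 and C9 configurations are lost there.

Step 5
Reactants: 8 the aldol imide
Product: 9 (2S,3S)-3-hydroxy-2-methyl-3-[9-(trimethylsilyl)-6,7,8,9-tetrahydro-5H-pyrrolo[1,2-a]azepin-1-yl]propanoic acid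
Conditions: LiOH, H2O2, THF/H2O, 0 °C; Na2SO3; AcOH to pH 5, 0 °C
Reagents that add atoms: hydrogen peroxide, OO
Why: Standard auxiliary cleavage: LiOOH attacks the exocyclic imide carbonyl selectively without epimerising C13, and the weakly acidic work-up avoids ionising the silyl carbinol.

Step 6
Reactants: 10 but-1-yne
Product: 12 potassium (E)-but-1-en-1-yltrifluoroborate, via catechol alkenylboronate 11 (not isolated)
Conditions: catecholborane, neat, 70 °C (sealed tube); then aq. KHF2, MeOH/Et2O, rt
Reagents that add atoms: catecholborane, [BH]1Oc2ccccc2O1; potassium hydrogen difluoride, F.[F-].[K+]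
Why: syn-Hydroboration of the terminal alkyne places boron on C1 and gives the E-alkenylboronate, which KHF2 converts into the stable trifluoroborate with retention of geometry.

Step 7
Reactants: 9 the β-hydroxy acid; 12 potassium (E)-but-1-en-1-yltrifluoroborate
Product: 13 (E)-but-1-en-1-yl (2S,3S)-3-hydroxy-2-methyl-3-[9-(trimethylsilyl)-6,7,8,9-tetrahydro-5H-pyrrolo[1,2-a]azepin-1-yl]propanoate
Conditions: Cu(OAc)2 (10 mol %), DMAP (20 mol %), 4 Å MS, O2 (1 atm), MeCN, 40 °C
Reagents that add atoms: none
Why: Chan–Lam-type copper-catalysed oxidative C–O coupling of a carboxylic acid with an alkenyltrifluoroborate transfers the alkenyl group with retention, which fixes the E enol ester needed for the trans C10/C11 relationship.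

Step 8
Reactants: 13 the (E)-but-1-enyl β-hydroxy ester
Product: 16 (9R,10R,11S,12R,13S)-tetracyclic lactone (13-epimer of 18), via acetate 14 (not isolated), via quinodimethane 15 (not isolated)
Conditions: Ac2O, DMAP, Et3N, MeCN, 0 °C; then slow addition to CsF in MeCN (final 2 mM), 70 °C
Reagents that add atoms: none
Why: Acetylation makes the C12–O bond ionisable and fluoride attack at silicon triggers a vinylogous (1,4) desilylative elimination to the pyrrole-2,3-quinodimethane 15 (C9=C9a and C1=C12 exocyclic, C1=C12 of E geometry), which the tethered enol ester traps in a thermal intramolecular Diels–Alder reaction driven by recovery of the pyrrole; the closest known type is the fluoride-induced generation and intramolecular cycloaddition of aryl and indole-2,3-quinodimethanes. The cyclohexene closes by suprafacial [4+2] union at C9–C10 and C11–C12, and the γ-lactone is the ring spanned by the three-atom tether (C13, C14, O) in its endo orientation, which gives the cis C11–C12 fusion. C9 and C12 follow from the diene geometry (ring-locked C9=C9a, C13 outside on C12), C10 and C11 from the E enol ester (ethyl trans to oxygen), and the absolute sense from C13: allylic 1,3-strain with the pyrrole C2–H keeps H13 in the diene plane, so the dienophile, held by C14, adds to the face opposite the C13 methyl group. The step needs endo-tether over exo-tether selectivity, expected from the short planar ester tether and the exo ethyl group, and cycloaddition faster than dimerisation, secured by high dilution; proton shifts of 15 to aromatic isomers are blocked because C13 and C8 sit outside on the diene termini. The product carries the C13 methyl trans to C1 (13S), which step 9 corrects.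

Step 9
Reactants: 16 the (13S)-tetracyclic lactone
Product: 18 (9R,10R,11S,12R,13R)-tetracyclic lactone, via lithium enolate 17 (not isolated)
Conditions: LiN(i-Pr)2, THF, −78 °C; 2,6-di-tert-butyl-4-methylphenol, −78 °C; H2O
Reagents that add atoms: none
Why: Epimerisation via the enolate: deprotonation at C13 and kinetic C-protonation of the lactone enolate from the convex face of the cis-fused bicycle (away from the cyclohexene ring) place the methyl group on the concave face, giving 13R with H11, H12 and H13 all cis.

Step 10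
Reactants: 19 (S)-2-methylbutanedioic acid
Product: 20 (S)-3-methyloxolane-2,5-dione
Conditions: AcCl, reflux; evaporate
Reagents that add atoms: none
Why: Dehydrative cyclisation of the diacid through the mixed acetic anhydride; the stereocentre is not enolised under these conditions.

Step 11
Reactants: 18 the (13R)-tetracyclic lactone; 20 (S)-3-methyloxolane-2,5-dione
Product: 21 (S)-2-methyl-4-oxo-4-[(9R,10R,11S,12R,13R)-tetracyclic lactone-3-yl]butanoic acid
Conditions: Sc(OTf)3 (10 mol %), MeNO2/CH2Cl2, 0 °C → rt
Reagents that add atoms: none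
Why: Friedel–Crafts acylation at C3, the only free α-position of the electron-rich pyrrole, opens the anhydride at its less hindered carbonyl (remote from the methyl group), which leaves the C20 stereocentre next to the free acid.

Step 12
Reactants: 21 the γ-keto acid
Product: 23 target compound, via hydroxy acid 22 (not isolated)
Conditions: RuCl[(R,R)-TsDPEN](p-cymene) (2 mol %), HCO2H/Et3N (5:2), DMF, 30 °C
Reagents that add atoms: none
Why: Noyori-type asymmetric transfer hydrogenation of the heteroaryl ketone under catalyst control (the (R,R)-ligand delivers hydride as it does to acetophenone, giving the 18R carbinol); the γ-hydroxy acid lactonises in the acidic medium to the trans-disubstituted lactone.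

Compound list
1 | 2-methyl-1H-pyrrole-3-carbonitrile | Cc1[nH]ccc1C#N | starting material
2 | 1,4-dibromobutane | BrCCCCBr | starting material
3 | 1-(4-bromobutyl)-2-methyl-1H-pyrrole-3-carbonitrile | Cc1c(C#N)ccn1CCCCBr | intermediate
4 | 6,7,8,9-tetrahydro-5H-pyrrolo[1,2-a]azepine-1-carbonitrile (not isolated) | N#Cc1ccn2CCCCCc12 | intermediate
5 | 9-(trimethylsilyl)-6,7,8,9-tetrahydro-5H-pyrrolo[1,2-a]azepine-1-carbonitrile, racemic | N#Cc1ccn2CCCCC([Si](C)(C)C)c12 | intermediate
6 | 9-(trimethylsilyl)-6,7,8,9-tetrahydro-5H-pyrrolo[1,2-a]azepine-1-carbaldehyde, racemic | O=Cc1ccn2CCCCC([Si](C)(C)C)c12 | intermediate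
7 | (S)-4-benzyl-3-propanoyl-1,3-oxazolidin-2-one | CCC(=O)N1[C@@H](Cc2ccccc2)COC1=O | starting material
8 | (S)-4-benzyl-3-{(2S,3S)-3-hydroxy-2-methyl-3-[9-(trimethylsilyl)-6,7,8,9-tetrahydro-5H-pyrrolo[1,2-a]azepin-1-yl]propanoyl}-1,3-oxazolidin-2-one, both C9 epimers | O=C(N1[C@@H](Cc2ccccc2)COC1=O)[C@@H](C)[C@H](O)c1ccn2CCCCC([Si](C)(C)C)c12 | intermediate
9 | (2S,3S)-3-hydroxy-2-methyl-3-[9-(trimethylsilyl)-6,7,8,9-tetrahydro-5H-pyrrolo[1,2-a]azepin-1-yl]propanoic acid | OC(=O)[C@@H](C)[C@H](O)c1ccn2CCCCC([Si](C)(C)C)c12 | intermediate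
10 | but-1-yne | CCC#C | starting material
11 | 2-[(E)-but-1-en-1-yl]-1,3,2-benzodioxaborole (not isolated) | CC/C=C/B1Oc2ccccc2O1 | intermediate
12 | potassium (E)-but-1-en-1-yltrifluoroborate | CC/C=C/[B-](F)(F)F.[K+] | intermediate
13 | (E)-but-1-en-1-yl (2S,3S)-3-hydroxy-2-methyl-3-[9-(trimethylsilyl)-6,7,8,9-tetrahydro-5H-pyrrolo[1,2-a]azepin-1-yl]propanoate | CC/C=C/OC(=O)[C@@H](C)[C@H](O)c1ccn2CCCCC([Si](C)(C)C)c12 | intermediate
14 | (E)-but-1-en-1-yl (2S,3S)-3-acetoxy-2-methyl-3-[9-(trimethylsilyl)-6,7,8,9-tetrahydro-5H-pyrrolo[1,2-a]azepin-1-yl]propanoate (not isolated) | CC/C=C/OC(=O)[C@@H](C)[C@H](OC(C)=O)c1ccn2CCCCC([Si](C)(C)C)c12 | intermediate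
15 | pyrrole-2,3-quinodimethane: (E)-but-1-en-1-yl (2S)-2-methyl-3-[(1E)-5,6,7,8-tetrahydro-1H-pyrrolo[1,2-a]azepin-1-ylidene]propanoate, C9=C9a and C1=C12 exocyclic (not isolated) | CC/C=C/OC(=O)[C@@H](C)/C=C1\C=CN2CCCCC=C12 | intermediate
16 | (9R,10R,11S,12R,13S)-tetracyclic lactone: pyrrolo[1,2-a]azepine with C9–C10H(Et)–C11H(O)–C12H–C1 cyclohexene and cis-fused lactone C11–O–C14(=O)–C13H(Me)–C12, methyl trans to C1 | CC[C@H]1[C@@H]2OC(=O)[C@@H](C)[C@@H]2c2ccn3c2[C@@H]1CCCC3 | intermediate
17 | lithium enolate of 16 (C13=C14–OLi, not isolated) | CC[C@H]1[C@@H]2OC(O[Li])=C(C)[C@@H]2c2ccn3c2[C@@H]1CCCC3 | intermediate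
18 | (9R,10R,11S,12R,13R)-tetracyclic lactone, methyl cis to C1 (H11, H12, H13 all cis) | CC[C@H]1[C@@H]2OC(=O)[C@H](C)[C@@H]2c2ccn3c2[C@@H]1CCCC3 | intermediate
19 | (S)-2-methylbutanedioic acid | C[C@@H](CC(=O)O)C(=O)O | starting material
20 | (S)-3-methyloxolane-2,5-dione | C[C@H]1CC(=O)OC1=O | intermediate
21 | (S)-2-methyl-4-oxo-4-[(9R,10R,11S,12R,13R)-tetracyclic lactone-3-yl]butanoic acid | CC[C@H]1[C@@H]2OC(=O)[C@H](C)[C@@H]2c2cc(C(=O)C[C@H](C)C(=O)O)n3c2[C@@H]1CCCC3 | intermediate
22 | (2S,4R)-4-hydroxy-2-methyl-4-[(9R,10R,11S,12R,13R)-tetracyclic lactone-3-yl]butanoic acid (not isolated) | CC[C@H]1[C@@H]2OC(=O)[C@H](C)[C@@H]2c2cc([C@H](O)C[C@H](C)C(=O)O)n3c2[C@@H]1CCCC3 | intermediate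
23 | target, (9R,10R,11S,12R,13R,18R,20S) | CC[C@H]1[C@@H]2OC(=O)[C@H](C)[C@@H]2c2cc([C@H]3C[C@H](C)C(=O)O3)n3c2[C@@H]1CCCC3 | target

Total step count: 12. Longest linear sequence: 10 steps (1, 2, 3, 4, 5, 7, 8, 9, 11, 12).

Steps most likely to fail

Step 8. The transient quinodimethane 15 may dimerise before the slow cycloaddition onto the unactivated enol ester (the ester tether must reach its s-cis conformation), or it may close through the exo-tether transition state to the trans-fused lactone. The fallback sets out from 9 and returns at 16; it activates the dienophile and makes the ring fusion correctable. Acid 9 is added to but-3-yn-2-one (N-methylmorpholine cat., CH2Cl2) to give the (E)-3-oxobut-1-enyl ester F1. MsCl/Et3N at −78 °C forms the mesylate F2, which on warming under dilution loses the silyl group to chloride and gives the quinodimethane F3. The now polarity-matched cycloaddition (nucleophilic C12 onto the enone β-carbon C11) gives the 10-acetyl lactone F4. Its C10 and C11 centres can equilibrate under mild base (enolisation, reversible β-elimination and oxa-Michael reclosure) to the cis-fused lactone with the equatorial acetyl group. The tosylhydrazone F5 (TsNHNH2, EtOH) is reduced with catecholborane then NaOAc (Caglioti reduction) to the ethyl compound 16.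

Step 7. Aerobic copper catalysis may oxidise the electron-rich, α-unsubstituted pyrrole or ionise the C12 carbinol next to the silyl trigger. The fallback sets out from 6 (with 12) and returns at 15; it moves the C–O coupling to a robust substrate and sets C13 by reagent control. Propanoic acid and 12 give (E)-but-1-enyl propanoate F6 under the step 7 conditions. Its boron enolate is formed with enantiopure 2-bromo-4,5-diphenyl-1,3-bis(p-tolylsulfonyl)-1,3,2-diazaborolidine and Et3N; the enantiomer of the reagent that gives 2S is used, and the C12 configuration is irrelevant because that centre becomes trigonal. Addition to aldehyde 6 gives the anti aldol F7. Acetylation under the step 8 conditions gives acetate F8, which with CsF gives 15.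

Step 9. Protonation of enolate 17 may show poor facial selectivity or occur on oxygen with later unselective tautomerisation, leaving the 13S epimer. The fallback sets out from 16 and returns at 18; it sets C13 by hydrogen-atom transfer instead. Enolate 17 is quenched with CBr4 at −78 °C to give the 13-bromo lactone F9. Radical debromination with (Me3Si)3SiH and Et3B/air at low temperature delivers hydrogen to the planar C13 radical from the open convex face and gives 18.

Further compounds
F1 | step 8 | (E)-3-oxobut-1-en-1-yl (2S,3S)-3-hydroxy-2-methyl-3-[9-(trimethylsilyl)-6,7,8,9-tetrahydro-5H-pyrrolo[1,2-a]azepin-1-yl]propanoate | CC(=O)/C=C/OC(=O)[C@@H](C)[C@H](O)c1ccn2CCCCC([Si](C)(C)C)c12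
F2 | step 8 | mesylate of F1 | CC(=O)/C=C/OC(=O)[C@@H](C)[C@H](OS(C)(=O)=O)c1ccn2CCCCC([Si](C)(C)C)c12
F3 | step 8 | quinodimethane with (E)-3-oxobut-1-enyl ester | CC(=O)/C=C/OC(=O)[C@@H](C)/C=C1\C=CN2CCCCC=C12
F4 | step 8 | 10-acetyl analogue of 16 | CC(=O)[C@H]1[C@@H]2OC(=O)[C@@H](C)[C@@H]2c2ccn3c2[C@@H]1CCCC3
F5 | step 8 | tosylhydrazone of F4 | CC(=NNS(=O)(=O)c1ccc(C)cc1)[C@H]1[C@@H]2OC(=O)[C@@H](C)[C@@H]2c2ccn3c2[C@@H]1CCCC3
F6 | step 7 | (E)-but-1-en-1-yl propanoate | CC/C=C/OC(=O)CC
F7 | step 7 | (E)-but-1-en-1-yl (2S,3R)-3-hydroxy-2-methyl-3-[9-(trimethylsilyl)-6,7,8,9-tetrahydro-5H-pyrrolo[1,2-a]azepin-1-yl]propanoate | CC/C=C/OC(=O)[C@@H](C)[C@@H](O)c1ccn2CCCCC([Si](C)(C)C)c12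
F8 | step 7 | acetate of F7 | CC/C=C/OC(=O)[C@@H](C)[C@@H](OC(C)=O)c1ccn2CCCCC([Si](C)(C)C)c12
F9 | step 9 | 13-bromo derivative of the tetracyclic lactone (bromine on the convex face) | CC[C@H]1[C@@H]2OC(=O)[C@](Br)(C)[C@@H]2c2ccn3c2[C@@H]1CCCC3
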